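## The problem

Podocarpusflavone A (28) is an unsymmetrical biflavone. A 5,7,4'-trihydroxyflavone (unit 1) is joined through C3' of its ring B to C8 of a 5,7-dihydroxy-4'-methoxyflavone (unit 2). There is no stereocentre, so the task is one of regiochemistry and oxygen differentiation.

The inter-unit bond ends at C8 of unit 2, a carbon of a phloroglucinol ring lying between the oxygenated carbons C7 and C8a. C6 is electronically almost equivalent, so any arylation of a preformed ring A, or any late closure of ring C, must tell C8 from C6. The resulting biaryl carries three ortho substituents, which makes cross-coupling at this position sluggish.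

Of the six oxygen substituents, five are free phenols and one is a methyl ether on ring B of unit 2. Every protecting group must therefore come off under conditions that leave an anisole-type ether alone. The 4H-chromen-4-one rings open with hydroxide or other nucleophiles at C2, and the phloroglucinol rings are easily C-alkylated by carbocations released in deprotection.

The feature that invites a ring-forming solution is ring A of unit 2 itself. It is a 1,3,5-trioxygenated benzene with the aryl group on C8, flanked by the oxygens on C7 and C8a and para to the oxygen-bearing C5. A vinylketene and an aryl ynol ether deliver exactly this pattern, with the three oxygens arriving as three different groups.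

## Retrosynthesis

**28 from 27.** The last operation cuts four O–C bonds: three benzyl ethers on unit 1 and the ethyl ether on O5 of unit 2, leaving the 4'-methyl ether. This choice fixes the protecting groups for the whole route. Benzyl arrives with the building blocks 1 and 23. Ethyl is the alkoxy group of the cyclobutenone 9 and ends up peri to the C4 carbonyl of unit 2, the one position where chelation-assisted Lewis-acid cleavage can remove a simple alkyl ether without touching a non-chelated aryl methyl ether. The forward step must remove benzyl cations before they alkylate the electron-rich rings.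

**27 from 26, and 26 from 21 and 23.** Ring C of unit 1 is opened at O1–C2 (cyclodehydration) and then at C2–C3 (Claisen condensation). This gives the flavone ester 21 and the acetophenone 23. The cut is preferred to a biaryl coupling of two complete flavones because ring A of unit 1 is a symmetrical phloroglucinol that poses no regiochemical question, and because the carboxyl carbon that becomes C2 is already on ring B. A direct ester–enolate condensation reaches the same 1,3-diketone as a Baker–Venkataraman acyl shift but avoids saponifying an ester beside a base-sensitive chromone. The silyl ether on O7 of unit 2 has done its work by then and is removed in the same flask via 25.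

**21 from 18, and 18 from 14 and 17.** Ring C of unit 2 is opened at C4–C4a (Friedel–Crafts acylation) and at O1–C2 (conjugate addition of a phenol to an ynoate). Phenol 14 has one free hydroxyl, on C8a, and one free ortho position, C4a, so the closure can only give the 8-aryl flavone. A route through C-acylation of ring A would have to choose between C4a and C6 again. The ynoate is used as its tert-butyl ester 17 so that acid can unmask the acrylic acid 19 and activate it as 20 while the methyl benzoate on ring B stays intact.

**14 from 8 and 9 (key disconnection).** Ring A of unit 2 is taken apart at C8–C8a and C6–C7, giving the aryl siloxyalkyne 8 and 3-ethoxycyclobut-2-en-1-one 9. This cut removes the hindered biaryl bond from the list of bonds to be made, since the aryl group is already on the alkyne carbon that becomes C8. It also produces the three oxygens as hydroxyl (C8a), silyl ether (C7) and ethyl ether (C5) in one operation. A cross-coupling at C8 would give neither result. The precursors are a four-carbon ring and a monosubstituted benzene. The forward reaction must deliver a single orientation of alkyne and ketene.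

**8 from 5, 5 from 4, 4 from 2 and 3, 2 from 1.** The ynol C–O bond is cut back to the terminal alkyne 5, by way of acetylide 6 and ynolate 7. The aryl–alkyne bond is cut back to iodide 2 and silylacetylene 3, and the benzyl ether to the commercial iodophenol ester 1. These are standard bonds. The one demand is that the acetylide oxidation spares the methyl ester.

**17 from 15, and 23 from 22.** The ynoate is cut at the alkyne–carboxyl bond to 4-ethynylanisole 15, by way of acetylide 16. The acetophenone is cut at two benzyl ether bonds to phloroacetophenone 22. Each is a single operation on a commercial compound.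

## Roads not taken

**Alternative 1:** Here ring B of unit 1 is the ring that is made, with the cut through C3'–C4' and C1'–C2'. The 8-ethynylflavone A2 (unit 2 complete) would add across C3 and C6 of the hydroxypyranone ester A3, and cycloreversion of the bridged lactone would give the hydroxy benzoate A1.
- Merits: A1 carries the free 4'-hydroxyl and the ester in the right 1,2,4-relationship. The bond to C8 is made as an unhindered alkyne–arene bond, not as a hindered biaryl bond. Ring A of unit 2 comes from cheap phloroglucinol chemistry with only benzyl groups.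
- Weak points: A2 has to be reached by halogenating a protected unit 2 at C8, which brings back the C8/C6 question. An aryl alkyne is a weak dienophile for an electron-rich hydroxypyranone, so high temperatures are likely. Orientation rests only on the modest polarisation of an arylacetylene, and the wrong orientation would put the ester meta to the hydroxyl.
- Comparison: Both plans build an arene next to the biaryl axis by cycloaddition. Alternative 1 avoids a sensitive ynol ether and an ethyl ether that needs special cleavage, and in that respect it is the better plan. The chosen plan sets against this a cycloaddition between strongly polarised partners, whose orientation is dictated by the mechanism, and it answers the C8/C6 question where alternative 1 postpones it.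

**Alternative 2:** Both pyranone rings are cut at C2–C3. Base would convert the biaryl diester A5 into the bis(1,3-diketone) A4 by two intramolecular acyl transfers, and one acid treatment would then close both rings.
- Merits: The end game is the shortest of all. Every phenol is benzyl-protected, so the final deprotection is cleaner than in the chosen plan and the methyl ether is never at risk.
- Weak points: The difficulty is moved into A5. Its three-fold ortho-substituted biaryl bond has to be made by cross-coupling onto an acetylphloroglucinol. The anisoyl group must then sit on the more hindered of the two hydroxyls ortho to the acetyl group, the one next to the aryl substituent, and acylation of the other would lead to the 6-linked isomer. A hindered aryl ester is also prone to plain cleavage in base instead of acyl transfer.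
- Comparison: Alternative 2 is better in step economy after the biaryl stage and in deprotection. The chosen plan offers in return that the hydroxyl on C8a is the only free one by construction, with no selection between two similar phenols against the steric bias.

**Alternative 3:** Ring C of unit 1 is cut at C4a–C4, C4–C3 and O1–C2. The iodophenol A7, a one-carbon carbonyl source and the alkyne A8 (unit 2 carrying ring B of unit 1) would be joined under palladium catalysis to give the pentabenzyl ether A6.
- Merits: It is the most convergent plan, forming three bonds in one step, and again uses only benzyl protection.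
- Weak points: The acyl-palladium/alkyne sequence can close to the five-membered benzofuranone instead of the chromone. A7 is electron-rich and has substituents on both sides of the iodide, so oxidative addition is slow and reduction of the C–I bond competes. A8 already contains the C3'–C8 bond, which must come from a hindered coupling at C8 of unit 2, so the key step leaves the central problem untouched.
- Comparison: Alternative 3 is better in convergence and in the final deprotection. The chosen plan makes the biaryl junction and the oxygen pattern the direct result of its key step.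

Key step: step 5

Assumptions: the target SMILES carries no axial descriptor, so the C3'–C8 axis is treated as configurationally mobile and no atroposelectivity is sought. 3-Ethoxycyclobut-2-en-1-one (9) is taken as a purchased compound.

## Route

Step 1
Reactants: 1 methyl 4-hydroxy-3-iodobenzoate
Product: 2 methyl 4-(benzyloxy)-3-iodobenzoate
Conditions: BnBr, K2CO3, DMF, rt
Reagents that add atoms: benzyl bromide, BrCc1ccccc1
Why: Williamson ether synthesis on an acidic phenol; the ester and the aryl iodide are inert to carbonate at room temperature.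

Step 2
Reactants: 2 methyl 4-(benzyloxy)-3-iodobenzoate; 3 ethynyl(trimethyl)silane
Product: 4 methyl 4-(benzyloxy)-3-[(trimethylsilyl)ethynyl]benzoate
Conditions: PdCl2(PPh3)2 (2 mol %), CuI (4 mol %), Et3N, THF, 40 °C
Reagents that add atoms: none
Why: Sonogashira coupling of an aryl iodide, which adds readily to zerovalent palladium; the silyl cap prevents a second arylation and alkyne homocoupling.

Step 3
Reactants: 4 methyl 4-(benzyloxy)-3-[(trimethylsilyl)ethynyl]benzoate
Product: 5 methyl 4-(benzyloxy)-3-ethynylbenzoate
Conditions: K2CO3 (cat.), MeOH–CH2Cl2, 0 °C to rt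
Reagents that add atoms: none
Why: Methanolysis of the C(sp)–Si bond; with a methyl ester in methanol any transesterification is degenerate.

Step 4
Reactants: 5 methyl 4-(benzyloxy)-3-ethynylbenzoate
Product: 8 methyl 4-(benzyloxy)-3-({[tri(propan-2-yl)silyl]oxy}ethynyl)benzoate, via lithium acetylide 6 (not isolated), via lithium ynolate 7 (not isolated)
Conditions: LiN(SiMe3)2, THF, −78 °C; t-BuOOLi (from t-BuOOH and LiN(SiMe3)2), −78 to 0 °C; i-Pr3SiOTf, −78 to 0 °C
Reagents that add atoms: tert-butyl hydroperoxide (used as its lithium salt), CC(C)(C)OO; tri(propan-2-yl)silyl trifluoromethanesulfonate, CC(C)[Si](OS(=O)(=O)C(F)(F)F)(C(C)C)C(C)C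
Why: Known oxidation of a lithium acetylide by lithium tert-butyl peroxide: the acetylide attacks the peroxide oxygen and expels tert-butoxide to give ynolate 7, which the bulky silyl triflate traps on oxygen as an isolable ynol silyl ether. The amide base does not add to the non-enolisable methyl ester at −78 °C, and the acetylide is consumed by oxygen transfer below 0 °C.

Step 5
Reactants: 8 methyl 4-(benzyloxy)-3-({[tri(propan-2-yl)silyl]oxy}ethynyl)benzoate; 9 3-ethoxycyclobut-2-en-1-one
Product: 14 methyl 4-(benzyloxy)-3-(4-ethoxy-2-hydroxy-6-{[tri(propan-2-yl)silyl]oxy}phenyl)benzoate, via vinylketene 10 (not isolated), via vinylcyclobutenone 11 (not isolated), via dienylketene 12 (not isolated), via cyclohexadienone 13 (not isolated)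
Conditions: PhMe, 80 to 110 °C, argon, sealed vessel; 9 (1.3 equiv) added in portions
Reagents that add atoms: none
Why: This is a Danheiser benzannulation of a cyclobutenone with a siloxyalkyne, a known pericyclic cascade. Heating opens 9 by 4π electrocyclic cleavage to vinylketene 10, which the electron-rich alkyne 8 traps in a regiospecific [2+2] cycloaddition to give 11. The polarisation of the ynol ether decides the orientation: its aryl-bearing carbon is the nucleophilic terminus and bonds to the ketene carbonyl carbon (C8–C8a), and the oxygen-bearing carbon bonds to the ketene α-carbon (C7–C6). A second 4π opening of 11 gives dienylketene 12, and ring A closes by thermal disrotatory 6π electrocyclisation to 13, whose tautomerisation to the phenol makes the sequence irreversible. No stereocentre is created; the one in 11 is lost on ring opening. The selectivity that matters is which oxygen ends up free: the only hydroxyl of 14 is the former ketene oxygen on C8a, next to the aryl-bearing C8, with the silyloxy group on C7 and the ethoxy group on C5. The ester and benzyl ether are spectators under neutral thermal conditions, and portionwise addition of 9 keeps the ketene concentration low so that acylation of the hindered phenol of 14 should stay minor.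

Step 6
Reactants: 15 1-ethynyl-4-methoxybenzene
Product: 17 tert-butyl 3-(4-methoxyphenyl)prop-2-ynoate, via lithium acetylide 16 (not isolated)
Conditions: n-BuLi, THF, −78 °C; Boc2O, −78 °C to rt
Reagents that add atoms: di-tert-butyl dicarbonate, CC(C)(C)OC(=O)OC(=O)OC(C)(C)C
Why: Acylation of a lithium acetylide with the dicarbonate is a standard route to tert-butyl alkynoates; the tert-butyl ester is chosen so that step 8 can release the acid without touching the methyl benzoate.

Step 7
Reactants: 14 methyl 4-(benzyloxy)-3-(4-ethoxy-2-hydroxy-6-{[tri(propan-2-yl)silyl]oxy}phenyl)benzoate; 17 tert-butyl 3-(4-methoxyphenyl)prop-2-ynoate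
Product: 18 methyl 4-(benzyloxy)-3-[2-{[(1Z)-3-tert-butoxy-1-(4-methoxyphenyl)-3-oxoprop-1-en-1-yl]oxy}-4-ethoxy-6-{[tri(propan-2-yl)silyl]oxy}phenyl]benzoate
Conditions: Cs2CO3 (0.5 equiv), DMF, 60 °C
Reagents that add atoms: none
Why: Oxa-Michael addition of a phenoxide to an arylpropiolate; anti addition should give mainly the Z enol ether, and any E isomer converges in step 8. Since 14 has a single free hydroxyl, only O1 of unit 2 is vinylated.

Step 8
Reactants: 18 methyl 4-(benzyloxy)-3-[2-{[(1Z)-3-tert-butoxy-1-(4-methoxyphenyl)-3-oxoprop-1-en-1-yl]oxy}-4-ethoxy-6-{[tri(propan-2-yl)silyl]oxy}phenyl]benzoate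
Product: 21 methyl 4-(benzyloxy)-3-[5-ethoxy-2-(4-methoxyphenyl)-4-oxo-7-{[tri(propan-2-yl)silyl]oxy}-4H-chromen-8-yl]benzoate, via acrylic acid 19 (not isolated), via mixed anhydride 20 (not isolated)
Conditions: CF3CO2H, CH2Cl2, 0 °C to rt; then (CF3CO)2O, rt
Reagents that add atoms: none
Why: Acidolysis of the tert-butyl ester, then intramolecular Friedel–Crafts acylation through the mixed trifluoroacetic anhydride. The acyl group can only reach C4a, the one free position ortho to O1, which is activated by three oxygens. Acid equilibrates the enol ether geometry, and the methyl ester, benzyl ether and aryl silyl ether should tolerate anhydrous trifluoroacetic acid at room temperature.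

Step 9
Reactants: 22 1-(2,4,6-trihydroxyphenyl)ethan-1-one
Product: 23 1-[2,4-bis(benzyloxy)-6-hydroxyphenyl]ethan-1-one
Conditions: BnBr (2.1 equiv), K2CO3, DMF, rt
Reagents that add atoms: benzyl bromide, BrCc1ccccc1
Why: Selective Williamson dibenzylation; the last ortho hydroxyl is held in a hydrogen bond to the acetyl carbonyl and resists alkylation with a limited amount of halide.

Step 10
Reactants: 21 methyl 4-(benzyloxy)-3-[5-ethoxy-2-(4-methoxyphenyl)-4-oxo-7-{[tri(propan-2-yl)silyl]oxy}-4H-chromen-8-yl]benzoate; 23 1-[2,4-bis(benzyloxy)-6-hydroxyphenyl]ethan-1-one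
Product: 26 1-[2,4-bis(benzyloxy)-6-hydroxyphenyl]-3-{4-(benzyloxy)-3-[5-ethoxy-7-hydroxy-2-(4-methoxyphenyl)-4-oxo-4H-chromen-8-yl]phenyl}propane-1,3-dione, via dilithium enolate 24 (not isolated), via silylated diketone 25 (not isolated)
Conditions: 23, LiN(SiMe3)2 (4 equiv), THF, −78 to −10 °C; 21, −78 °C to rt; then Bu4NF, 0 °C; aq. NH4Cl
Reagents that add atoms: none
Why: Claisen condensation of the phenoxide–enolate of 23 with the methyl ester, driven by deprotonation of the β-diketone; it gives the diketone a Baker–Venkataraman acyl shift would give, without prior saponification. Fluoride then cleaves the aryl silyl ether on O7 of unit 2, which is no longer needed.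

Step 11
Reactants: 26 1-[2,4-bis(benzyloxy)-6-hydroxyphenyl]-3-{4-(benzyloxy)-3-[5-ethoxy-7-hydroxy-2-(4-methoxyphenyl)-4-oxo-4H-chromen-8-yl]phenyl}propane-1,3-dione
Product: 27 8-{2-(benzyloxy)-5-[5,7-bis(benzyloxy)-4-oxo-4H-chromen-2-yl]phenyl}-5-ethoxy-7-hydroxy-2-(4-methoxyphenyl)-4H-chromen-4-one
Conditions: H2SO4 (cat.), AcOH, 80 °C
Reagents that add atoms: none
Why: Acid-catalysed cyclodehydration of an o-hydroxyaryl 1,3-diketone, the closing stage of a Baker–Venkataraman flavone synthesis: the phenol adds to the carbonyl next to ring B and loss of water gives the chromen-4-one of unit 1.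

Step 12
Reactants: 27 8-{2-(benzyloxy)-5-[5,7-bis(benzyloxy)-4-oxo-4H-chromen-2-yl]phenyl}-5-ethoxy-7-hydroxy-2-(4-methoxyphenyl)-4H-chromen-4-one
Product: 28 podocarpusflavone A, 8-[5-(5,7-dihydroxy-4-oxo-4H-chromen-2-yl)-2-hydroxyphenyl]-5,7-dihydroxy-2-(4-methoxyphenyl)-4H-chromen-4-one
Conditions: BCl3 (excess), C6HMe5, CH2Cl2, −78 °C to rt; MeOH, then aqueous work-up
Reagents that add atoms: none
Why: Lewis-acid ether cleavage: BCl3 removes aryl benzyl ethers at low temperature while pentamethylbenzene traps the benzyl cations. On warming, the ethyl ether on O5 of unit 2, held in a boron chelate with the C4 carbonyl, is cleaved by chloride, whereas the non-chelated 4'-methyl ether should remain.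

## Compound list

1 | methyl 4-hydroxy-3-iodobenzoate | COC(=O)c1ccc(O)c(I)c1 | starting material
2 | methyl 4-(benzyloxy)-3-iodobenzoate | COC(=O)c1ccc(OCc2ccccc2)c(I)c1 | intermediate
3 | ethynyl(trimethyl)silane | C[Si](C)(C)C#C | starting material
4 | methyl 4-(benzyloxy)-3-[(trimethylsilyl)ethynyl]benzoate | COC(=O)c1ccc(OCc2ccccc2)c(C#C[Si](C)(C)C)c1 | intermediate
5 | methyl 4-(benzyloxy)-3-ethynylbenzoate | COC(=O)c1ccc(OCc2ccccc2)c(C#C)c1 | intermediate
6 | lithium [2-(benzyloxy)-5-(methoxycarbonyl)phenyl]acetylide | COC(=O)c1ccc(OCc2ccccc2)c(C#C[Li])c1 | intermediate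
7 | lithium 2-[2-(benzyloxy)-5-(methoxycarbonyl)phenyl]ethyn-1-olate | COC(=O)c1ccc(OCc2ccccc2)c(C#CO[Li])c1 | intermediate
8 | methyl 4-(benzyloxy)-3-({[tri(propan-2-yl)silyl]oxy}ethynyl)benzoate | COC(=O)c1ccc(OCc2ccccc2)c(C#CO[Si](C(C)C)(C(C)C)C(C)C)c1 | intermediate
9 | 3-ethoxycyclobut-2-en-1-one | CCOC1=CC(=O)C1 | starting material
10 | 3-ethoxybuta-1,3-dien-1-one (vinylketene) | C=C(OCC)C=C=O | intermediate
11 | methyl 4-(benzyloxy)-3-[3-(1-ethoxyethenyl)-4-oxo-2-{[tri(propan-2-yl)silyl]oxy}cyclobut-1-en-1-yl]benzoate (racemic) | COC(=O)c1ccc(OCc2ccccc2)c(C2=C(O[Si](C(C)C)(C(C)C)C(C)C)C(C(=C)OCC)C2=O)c1 | intermediate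
12 | methyl 4-(benzyloxy)-3-[(3E)-5-ethoxy-1-oxo-3-{[tri(propan-2-yl)silyl]oxy}hexa-1,3,5-trien-2-yl]benzoate | COC(=O)c1ccc(OCc2ccccc2)c(C(=C=O)/C(O[Si](C(C)C)(C(C)C)C(C)C)=C\C(=C)OCC)c1 | intermediate
13 | methyl 4-(benzyloxy)-3-(4-ethoxy-6-oxo-2-{[tri(propan-2-yl)silyl]oxy}cyclohexa-1,3-dien-1-yl)benzoate | COC(=O)c1ccc(OCc2ccccc2)c(C2=C(O[Si](C(C)C)(C(C)C)C(C)C)C=C(OCC)CC2=O)c1 | intermediate
14 | methyl 4-(benzyloxy)-3-(4-ethoxy-2-hydroxy-6-{[tri(propan-2-yl)silyl]oxy}phenyl)benzoate | COC(=O)c1ccc(OCc2ccccc2)c(-c2c(O)cc(OCC)cc2O[Si](C(C)C)(C(C)C)C(C)C)c1 | intermediate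
15 | 1-ethynyl-4-methoxybenzene | C#Cc1ccc(OC)cc1 | starting material
16 | lithium (4-methoxyphenyl)acetylide | [Li]C#Cc1ccc(OC)cc1 | intermediate
17 | tert-butyl 3-(4-methoxyphenyl)prop-2-ynoate | COc1ccc(C#CC(=O)OC(C)(C)C)cc1 | intermediate
18 | methyl 4-(benzyloxy)-3-[2-{[(1Z)-3-tert-butoxy-1-(4-methoxyphenyl)-3-oxoprop-1-en-1-yl]oxy}-4-ethoxy-6-{[tri(propan-2-yl)silyl]oxy}phenyl]benzoate | COC(=O)c1ccc(OCc2ccccc2)c(-c2c(O/C(=C\C(=O)OC(C)(C)C)c3ccc(OC)cc3)cc(OCC)cc2O[Si](C(C)C)(C(C)C)C(C)C)c1 | intermediate
19 | (2Z)-3-{2-[2-(benzyloxy)-5-(methoxycarbonyl)phenyl]-5-ethoxy-3-{[tri(propan-2-yl)silyl]oxy}phenoxy}-3-(4-methoxyphenyl)prop-2-enoic acid | COC(=O)c1ccc(OCc2ccccc2)c(-c2c(O/C(=C\C(=O)O)c3ccc(OC)cc3)cc(OCC)cc2O[Si](C(C)C)(C(C)C)C(C)C)c1 | intermediate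
20 | mixed anhydride of 19 with trifluoroacetic acid | COC(=O)c1ccc(OCc2ccccc2)c(-c2c(O/C(=C\C(=O)OC(=O)C(F)(F)F)c3ccc(OC)cc3)cc(OCC)cc2O[Si](C(C)C)(C(C)C)C(C)C)c1 | intermediate
21 | methyl 4-(benzyloxy)-3-[5-ethoxy-2-(4-methoxyphenyl)-4-oxo-7-{[tri(propan-2-yl)silyl]oxy}-4H-chromen-8-yl]benzoate | COC(=O)c1ccc(OCc2ccccc2)c(-c2c(O[Si](C(C)C)(C(C)C)C(C)C)cc(OCC)c3c(=O)cc(-c4ccc(OC)cc4)oc23)c1 | intermediate
22 | 1-(2,4,6-trihydroxyphenyl)ethan-1-one | CC(=O)c1c(O)cc(O)cc1O | starting material
23 | 1-[2,4-bis(benzyloxy)-6-hydroxyphenyl]ethan-1-one | CC(=O)c1c(O)cc(OCc2ccccc2)cc1OCc1ccccc1 | intermediate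
24 | dilithium 1-[2,4-bis(benzyloxy)-6-oxidophenyl]ethen-1-olate | [Li]OC(=C)c1c(O[Li])cc(OCc2ccccc2)cc1OCc1ccccc1 | intermediate
25 | 1-[2,4-bis(benzyloxy)-6-hydroxyphenyl]-3-{4-(benzyloxy)-3-[5-ethoxy-2-(4-methoxyphenyl)-4-oxo-7-{[tri(propan-2-yl)silyl]oxy}-4H-chromen-8-yl]phenyl}propane-1,3-dione (present as its lithium salt) | O=C(CC(=O)c1ccc(OCc2ccccc2)c(-c2c(O[Si](C(C)C)(C(C)C)C(C)C)cc(OCC)c3c(=O)cc(-c4ccc(OC)cc4)oc23)c1)c1c(O)cc(OCc2ccccc2)cc1OCc1ccccc1 | intermediate
26 | 1-[2,4-bis(benzyloxy)-6-hydroxyphenyl]-3-{4-(benzyloxy)-3-[5-ethoxy-7-hydroxy-2-(4-methoxyphenyl)-4-oxo-4H-chromen-8-yl]phenyl}propane-1,3-dione | O=C(CC(=O)c1ccc(OCc2ccccc2)c(-c2c(O)cc(OCC)c3c(=O)cc(-c4ccc(OC)cc4)oc23)c1)c1c(O)cc(OCc2ccccc2)cc1OCc1ccccc1 | intermediate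
27 | 8-{2-(benzyloxy)-5-[5,7-bis(benzyloxy)-4-oxo-4H-chromen-2-yl]phenyl}-5-ethoxy-7-hydroxy-2-(4-methoxyphenyl)-4H-chromen-4-one | CCOc1cc(O)c(-c2cc(-c3cc(=O)c4c(OCc5ccccc5)cc(OCc5ccccc5)cc4o3)ccc2OCc2ccccc2)c2oc(-c3ccc(OC)cc3)cc(=O)c12 | intermediate
28 | podocarpusflavone A, 8-[5-(5,7-dihydroxy-4-oxo-4H-chromen-2-yl)-2-hydroxyphenyl]-5,7-dihydroxy-2-(4-methoxyphenyl)-4H-chromen-4-one | COc1ccc(-c2cc(=O)c3c(O)cc(O)c(-c4cc(-c5cc(=O)c6c(O)cc(O)cc6o5)ccc4O)c3o2)cc1 | target

## Step count and risks

Total: 12 steps. Longest linear sequence: 10 steps (steps 1, 2, 3, 4, 5, 7, 8, 10, 11, 12, from 1 to 28). Steps 6 and 9 are one-step side branches.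

**Step 5 (key step).** The most likely failure is slow electrocyclic opening of the cyclobutenone, whose enol ether is conjugated with the carbonyl. The temperature then needed could cause thermal decomposition of the siloxyalkyne or acylation of the product phenol by the ketene. Orientation is not expected to be the problem.
Fallback: generate the same vinylketene at room temperature by a photochemical Wolff rearrangement. 3-Ethoxybut-3-en-2-one F1 would be made from lithiated ethyl vinyl ether and N-methoxy-N-methylacetamide. Detrifluoroacetylative diazo transfer (LiN(SiMe3)2, 2,2,2-trifluoroethyl trifluoroacetate, then methanesulfonyl azide and Et3N) would convert it into 1-diazo-3-ethoxybut-3-en-2-one F2. Irradiation of F2 with the siloxyalkyne sets out from 8, passes through 10 and 11, and after brief warming to complete the opening and closure of 11 comes back to the route at 14.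

**Step 4.** Attack of the acetylide or the peroxide anion on the methyl ester may compete with oxygen transfer while the mixture warms towards 0 °C.
Fallback: mask the carboxyl as its lithium salt. Setting out from 5, saponification (LiOH) gives 4-(benzyloxy)-3-ethynylbenzoic acid F3. Its dianion is oxidised in the same way and both oxygens are silylated to give the silyl ester tri(propan-2-yl)silyl 4-(benzyloxy)-3-({[tri(propan-2-yl)silyl]oxy}ethynyl)benzoate F4. F4 enters the benzannulation with 9 under the conditions of step 5 to give tri(propan-2-yl)silyl 4-(benzyloxy)-3-(4-ethoxy-2-hydroxy-6-{[tri(propan-2-yl)silyl]oxy}phenyl)benzoate F5. Mild hydrolysis of the labile silyl ester (K2CO3, MeOH–H2O, 0 °C) gives 4-(benzyloxy)-3-(4-ethoxy-2-hydroxy-6-{[tri(propan-2-yl)silyl]oxy}phenyl)benzoic acid F6. Methylation of the acid only, with (trimethylsilyl)diazomethane in methanol–toluene, comes back to the route at 14.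

**Step 7.** Conjugate addition of a hindered, ortho-arylated phenoxide to a β-aryl ynoate may be sluggish. At the temperatures then required, transfer or loss of the silyl group on O7 would erase the oxygen differentiation set in step 5.
Fallback: build ring C of unit 2 by carbonylative annulation. Setting out from 14, iodination with N-iodosuccinimide ortho to the free hydroxyl (the para position is shielded by the silyloxy group) gives methyl 4-(benzyloxy)-3-(4-ethoxy-2-hydroxy-3-iodo-6-{[tri(propan-2-yl)silyl]oxy}phenyl)benzoate F7. A palladium-catalysed carbonylative coupling of F7 with alkyne 15 (PdCl2(PPh3)2, carbon monoxide, Et2NH), followed by six-membered ring closure of the resulting o-hydroxyaryl ynone, comes back to the route at 21.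

**Step 10.** The Claisen condensation of an electron-rich benzoate may stall through proton transfer between enolate and product or through reversibility. Conjugate attack of the enolate at C2 of the chromone of unit 2 is a possible side reaction.
Fallback: stepwise Baker–Venkataraman sequence. Setting out from 21, neutral ester cleavage with Me3SnOH gives 4-(benzyloxy)-3-[5-ethoxy-2-(4-methoxyphenyl)-4-oxo-7-{[tri(propan-2-yl)silyl]oxy}-4H-chromen-8-yl]benzoic acid F8. Carbodiimide esterification (EDC·HCl, DMAP) with 23 gives 2-acetyl-3,5-bis(benzyloxy)phenyl 4-(benzyloxy)-3-[5-ethoxy-2-(4-methoxyphenyl)-4-oxo-7-{[tri(propan-2-yl)silyl]oxy}-4H-chromen-8-yl]benzoate F9. LiN(SiMe3)2 then induces the intramolecular acyl transfer to 25, and desilylation with Bu4NF comes back to the route at 26.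

**Step 12.** Cleavage of the ethyl ether on O5 of unit 2 may be incomplete at temperatures that are still safe for the 4'-methyl ether, because chloride attack on an ethyl group is slower than on a methyl group. C-benzylation of the phloroglucinol rings is possible if cation trapping falls behind.
Fallback: split the deprotection into two mechanistically different operations. Setting out from 27, hydrogenolysis (H2, Pd/C, THF–MeOH) removes the three benzyl groups without any cation, giving 8-[5-(5,7-dihydroxy-4-oxo-4H-chromen-2-yl)-2-hydroxyphenyl]-5-ethoxy-7-hydroxy-2-(4-methoxyphenyl)-4H-chromen-4-one F10. Chelation-directed dealkylation with AlCl3 and NaI in MeCN, in which iodide is the nucleophile, then removes only the peri ethyl group and comes back to the route at 28.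

## Further compounds

F1 | step 5 | 3-ethoxybut-3-en-2-one | CC(=O)C(=C)OCC
F2 | step 5 | 1-diazo-3-ethoxybut-3-en-2-one | C=C(OCC)C(=O)C=[N+]=[N-]
F3 | step 4 | 4-(benzyloxy)-3-ethynylbenzoic acid | OC(=O)c1ccc(OCc2ccccc2)c(C#C)c1
F4 | step 4 | tri(propan-2-yl)silyl 4-(benzyloxy)-3-({[tri(propan-2-yl)silyl]oxy}ethynyl)benzoate | CC(C)[Si](OC(=O)c1ccc(OCc2ccccc2)c(C#CO[Si](C(C)C)(C(C)C)C(C)C)c1)(C(C)C)C(C)C
F5 | step 4 | tri(propan-2-yl)silyl 4-(benzyloxy)-3-(4-ethoxy-2-hydroxy-6-{[tri(propan-2-yl)silyl]oxy}phenyl)benzoate | CC(C)[Si](OC(=O)c1ccc(OCc2ccccc2)c(-c2c(O)cc(OCC)cc2O[Si](C(C)C)(C(C)C)C(C)C)c1)(C(C)C)C(C)C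
F6 | step 4 | 4-(benzyloxy)-3-(4-ethoxy-2-hydroxy-6-{[tri(propan-2-yl)silyl]oxy}phenyl)benzoic acid | OC(=O)c1ccc(OCc2ccccc2)c(-c2c(O)cc(OCC)cc2O[Si](C(C)C)(C(C)C)C(C)C)c1
F7 | step 7 | methyl 4-(benzyloxy)-3-(4-ethoxy-2-hydroxy-3-iodo-6-{[tri(propan-2-yl)silyl]oxy}phenyl)benzoate | COC(=O)c1ccc(OCc2ccccc2)c(-c2c(O)c(I)c(OCC)cc2O[Si](C(C)C)(C(C)C)C(C)C)c1
F8 | step 10 | 4-(benzyloxy)-3-[5-ethoxy-2-(4-methoxyphenyl)-4-oxo-7-{[tri(propan-2-yl)silyl]oxy}-4H-chromen-8-yl]benzoic acid | OC(=O)c1ccc(OCc2ccccc2)c(-c2c(O[Si](C(C)C)(C(C)C)C(C)C)cc(OCC)c3c(=O)cc(-c4ccc(OC)cc4)oc23)c1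
F9 | step 10 | 2-acetyl-3,5-bis(benzyloxy)phenyl 4-(benzyloxy)-3-[5-ethoxy-2-(4-methoxyphenyl)-4-oxo-7-{[tri(propan-2-yl)silyl]oxy}-4H-chromen-8-yl]benzoate | CC(=O)c1c(OC(=O)c2ccc(OCc3ccccc3)c(-c3c(O[Si](C(C)C)(C(C)C)C(C)C)cc(OCC)c4c(=O)cc(-c5ccc(OC)cc5)oc34)c2)cc(OCc2ccccc2)cc1OCc1ccccc1
F10 | step 12 | 8-[5-(5,7-dihydroxy-4-oxo-4H-chromen-2-yl)-2-hydroxyphenyl]-5-ethoxy-7-hydroxy-2-(4-methoxyphenyl)-4H-chromen-4-one | CCOc1cc(O)c(-c2cc(-c3cc(=O)c4c(O)cc(O)cc4o3)ccc2O)c2oc(-c3ccc(OC)cc3)cc(=O)c12
A1 | alternative 1 | methyl 3-[5,7-bis(benzyloxy)-2-(4-methoxyphenyl)-4-oxo-4H-chromen-8-yl]-4-hydroxybenzoate | COc1ccc(-c2cc(=O)c3c(OCc4ccccc4)cc(OCc4ccccc4)c(-c4cc(C(=O)OC)ccc4O)c3o2)cc1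
A2 | alternative 1 | 5,7-bis(benzyloxy)-8-ethynyl-2-(4-methoxyphenyl)-4H-chromen-4-one | C#Cc1c(OCc2ccccc2)cc(OCc2ccccc2)c2c(=O)cc(-c3ccc(OC)cc3)oc12
A3 | alternative 1 | methyl 3-hydroxy-2-oxo-2H-pyran-6-carboxylate | COC(=O)c1ccc(O)c(=O)o1
A4 | alternative 2 | 1-[2,4-bis(benzyloxy)-6-hydroxyphenyl]-3-[4-(benzyloxy)-3-{4,6-bis(benzyloxy)-2-hydroxy-3-[3-(4-methoxyphenyl)-3-oxopropanoyl]phenyl}phenyl]propane-1,3-dione | COc1ccc(C(=O)CC(=O)c2c(O)c(-c3cc(C(=O)CC(=O)c4c(O)cc(OCc5ccccc5)cc4OCc4ccccc4)ccc3OCc3ccccc3)c(OCc3ccccc3)cc2OCc2ccccc2)cc1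
A5 | alternative 2 | 2-acetyl-3,5-bis(benzyloxy)phenyl 4-(benzyloxy)-3-{3-acetyl-4,6-bis(benzyloxy)-2-[(4-methoxybenzoyl)oxy]phenyl}benzoate | COc1ccc(C(=O)Oc2c(C(C)=O)c(OCc3ccccc3)cc(OCc3ccccc3)c2-c2cc(C(=O)Oc3cc(OCc4ccccc4)cc(OCc4ccccc4)c3C(C)=O)ccc2OCc2ccccc2)cc1
A6 | alternative 3 | 5,7-bis(benzyloxy)-8-{2-(benzyloxy)-5-[5,7-bis(benzyloxy)-4-oxo-4H-chromen-2-yl]phenyl}-2-(4-methoxyphenyl)-4H-chromen-4-one | COc1ccc(-c2cc(=O)c3c(OCc4ccccc4)cc(OCc4ccccc4)c(-c4cc(-c5cc(=O)c6c(OCc7ccccc7)cc(OCc7ccccc7)cc6o5)ccc4OCc4ccccc4)c3o2)cc1
A7 | alternative 3 | 3,5-bis(benzyloxy)-2-iodophenol | Oc1cc(OCc2ccccc2)cc(OCc2ccccc2)c1I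
A8 | alternative 3 | 5,7-bis(benzyloxy)-8-[2-(benzyloxy)-5-ethynylphenyl]-2-(4-methoxyphenyl)-4H-chromen-4-one | C#Cc1ccc(OCc2ccccc2)c(-c2c(OCc3ccccc3)cc(OCc3ccccc3)c3c(=O)cc(-c4ccc(OC)cc4)oc23)c1
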